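## Retrosynthetic overview

- **Feature:** C3, C2 and the C(CH3)2 unit on C2 of the dihydrofuran ring make up the C5 chain of isoprene. This chain is joined to aromatic ring A only through C3–C3a and O1–C2. Ring A is a phloroglucinol nucleus acylated at C5 by a p-coumaroyl unit.
- **Last disconnections:** global acidolysis (three aryl MOM ethers, one TES ether), then C5–C(=O), which leads back to a C5 aryllithium (between the C4 and C6 OMOM groups) and the Weinreb amide of O-MOM p-coumaric acid.
- **Side chain:** the tertiary alcohol comes from the isopropenyl group by Markovnikov hydrogen-atom-transfer hydration.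
- **Ring formation:** rings A and B are bought, so the dihydrofuran is the only ring made. It comes from 2-iodo-3,5-bis(methoxymethoxy)phenol and isoprene by enantioselective Pd heteroannulation, which also sets C2 (S).
- **Precursor:** the iodophenol comes from phloroglucinol by bis-MOM protection and iodination ortho to the remaining OH.

Key step: step 3

Assumption: the sense of induction of the chiral ligand on this iodophenol cannot be assigned in advance. Both ligand antipodes are accessible, and the one that delivers the 2S annulation product is used, with the assignment made by chiroptical correlation with the marmesin-type series.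

## Route

Step 1
Reactants: 1 phloroglucinol
Product: 2 3,5-bis(methoxymethoxy)phenol
Conditions: MOMCl (2.0 equiv), i-Pr2NEt (2.2 equiv), DMF, 0 °C → rt
Reagents that add atoms: chloromethyl methyl ether, COCCl
Why: Base-mediated O-alkylation (MOM acetal formation) of three equivalent phenols; with two equivalents of MOMCl the distribution centres on the bis-ether, which is separated chromatographically from the mono- and tris-ethers, the former being recyclable.

Step 2
Reactants: 2 3,5-bis(methoxymethoxy)phenol
Product: 3 2-iodo-3,5-bis(methoxymethoxy)phenol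
Conditions: NIS (1.0 equiv), CH2Cl2, −20 → 0 °C, dark
Reagents that add atoms: N-iodosuccinimide, O=C1CCC(=O)N1I
Why: Electrophilic aromatic iodination of a strongly activated ring; the two equivalent positions ortho to the free OH are statistically favoured, less crowded than the site flanked by two OMOM groups and reached by hydrogen-bond-guided delivery of NIS in a non-polar solvent, while one equivalent at low temperature holds back di-iodination.

Step 3
Reactants: 3 2-iodo-3,5-bis(methoxymethoxy)phenol; 4 isoprene
Product: 5 (2S)-4,6-bis(methoxymethoxy)-2-(prop-1-en-2-yl)-2,3-dihydro-1-benzofuran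
Conditions: Pd2(dba)3·CHCl3 (2.5 mol %), chiral tert-butanesulfinamide–monophosphine ligand L* (Sadphos class, 10 mol %), K2CO3 (2 equiv), 4 (5 equiv), toluene, sealed tube, 60 °C
Reagents that add atoms: none
Why: Pd(0) inserts into the C–I bond of 3, the aryl–Pd species adds across the unsubstituted vinyl group of isoprene with the aryl carbon going to the terminal CH2 (C3a–C3), and the alkyl–Pd so formed collapses to a 2-methyl-π-allyl complex tethered to the phenoxide, which forms O1–C2 and releases Pd(0). The closest known reaction type is the Larock heteroannulation of o-halophenols with 1,3-dienes (a Heck/Tsuji–Trost cascade), for which enantioselective versions with chiral phosphine ligands are established. The dihydrofuran ring closes in a 5-exo mode at the substituted allyl terminus, whereas attack at the CH2 terminus would require a seven-membered ring and is kinetically disfavoured. C2 is the only new stereocentre and is ligand-controlled: the two diastereomeric π-allyl complexes exchange palladium faces by η3–η1–η3 slippage through the unsubstituted CH2 terminus faster than the C–O bond forms, so the chiral pocket selects the complex that leads to 2S (dynamic kinetic asymmetric allylic etherification). Site selectivity on the diene rests on the methyl branch, which shields the 1,1-disubstituted alkene from carbopalladation, and site selectivity on the arene is fixed by the iodine (C3a) and by the single free OH (O1), the MOM ethers being inert. The electron-rich phenoxide is a poor leaving group, so re-ionisation of the allyl aryl ether 5 by Pd(0) and the loss of enantiopurity that would follow should be slow.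

Step 4
Reactants: 5 (2S)-4,6-bis(methoxymethoxy)-2-(prop-1-en-2-yl)-2,3-dihydro-1-benzofuran
Product: 7 2-[(2S)-4,6-bis(methoxymethoxy)-2,3-dihydro-1-benzofuran-2-yl]propan-2-ol, via tertiary hydroperoxide 6 (not isolated)
Conditions: Co(acac)2 (20 mol %), PhSiH3 (2 equiv), O2 (1 atm), THF, rt; then PPh3, rt
Reagents that add atoms: dioxygen, O=O
Why: Mukaiyama hydration: cobalt-hydride hydrogen-atom transfer to the terminal CH2 gives the tertiary radical (Markovnikov), which is captured by O2 much faster than it could expel the β-aryloxy group, and the peroxide is reduced by PPh3; C2 is not involved and keeps its configuration.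

Step 5
Reactants: 7 2-[(2S)-4,6-bis(methoxymethoxy)-2,3-dihydro-1-benzofuran-2-yl]propan-2-ol
Product: 8 triethyl({2-[(2S)-4,6-bis(methoxymethoxy)-2,3-dihydro-1-benzofuran-2-yl]propan-2-yl}oxy)silane
Conditions: TESCl, imidazole, DMAP (cat.), DMF, rt → 40 °C
Reagents that add atoms: chlorotriethylsilane, CC[Si](Cl)(CC)CC
Why: Imidazole-promoted silylation masks the tertiary OH so that no lithium alkoxide next to O1 can steer the later metalation towards C7, and the chloride/imidazole conditions avoid the acetal cleavage that silyl triflates can cause on aryl MOM ethers.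

Step 6
Reactants: 9 p-coumaric acid
Product: 10 (E)-3-(4-hydroxyphenyl)-N-methoxy-N-methylprop-2-enamide
Conditions: MeNHOMe·HCl, EDC·HCl, HOBt (cat.), NMM, CH2Cl2–DMF, 0 °C → rt
Reagents that add atoms: N,O-dimethylhydroxylamine hydrochloride, CNOC.Cl
Why: Carbodiimide amide coupling (Weinreb amide formation) in which the amine outcompetes the phenol for the activated ester and the E-alkene is untouched.

Step 7
Reactants: 10 (E)-3-(4-hydroxyphenyl)-N-methoxy-N-methylprop-2-enamide
Product: 11 (E)-N-methoxy-3-[4-(methoxymethoxy)phenyl]-N-methylprop-2-enamide
Conditions: MOMCl, i-Pr2NEt, CH2Cl2, 0 °C → rt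
Reagents that add atoms: chloromethyl methyl ether, COCCl
Why: MOM acetal formation on the phenol removes the only acidic proton that would quench the aryllithium in step 8 and uses the same acid-labile group as ring A.

Step 8
Reactants: 8 triethyl({2-[(2S)-4,6-bis(methoxymethoxy)-2,3-dihydro-1-benzofuran-2-yl]propan-2-yl}oxy)silane; 11 (E)-N-methoxy-3-[4-(methoxymethoxy)phenyl]-N-methylprop-2-enamide
Product: 14 (E)-1-[(2S)-4,6-bis(methoxymethoxy)-2-{2-[(triethylsilyl)oxy]propan-2-yl}-2,3-dihydro-1-benzofuran-5-yl]-3-[4-(methoxymethoxy)phenyl]prop-2-en-1-one, via C5-aryllithium 12 (not isolated), via lithium hemiaminal chelate 13 (not isolated)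
Conditions: n-BuLi (1.1 equiv), THF, 0 °C, 1 h; then 11, −78 → 0 °C; aq NH4Cl
Reagents that add atoms: none
Why: Directed ortho-metalation followed by Weinreb ketone synthesis: C5–H sits between two chelating OMOM groups and is removed in preference to C7–H (one OMOM plus the ring ether), and 1,2-addition of 12 to the amide gives the five-membered lithium chelate 13, which collapses to the enone only on quench so that neither over-addition nor alkene isomerisation occurs.

Step 9
Reactants: 14 (E)-1-[(2S)-4,6-bis(methoxymethoxy)-2-{2-[(triethylsilyl)oxy]propan-2-yl}-2,3-dihydro-1-benzofuran-5-yl]-3-[4-(methoxymethoxy)phenyl]prop-2-en-1-one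
Product: 15 (E)-1-[(2S)-4,6-dihydroxy-2-(2-hydroxypropan-2-yl)-2,3-dihydro-1-benzofuran-5-yl]-3-(4-hydroxyphenyl)prop-2-en-1-one
Conditions: HCl (ca. 1 M in MeOH), rt; dilution with water, extraction, no basic wash
Reagents that add atoms: none
Why: Acid-catalysed transacetalisation of the three aryl MOM ethers and solvolysis of the TES ether in methanol; the tertiary alcohol is protected from ionisation by the adjacent C2–O1 bond, no bond at C2 is broken, and low temperature together with an acidic, base-free work-up keeps the 2',6'-dihydroxychalcone from closing to a flavanone.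

## Compound list

1 | phloroglucinol (benzene-1,3,5-triol) | Oc1cc(O)cc(O)c1 | starting material
2 | 3,5-bis(methoxymethoxy)phenol | COCOc1cc(O)cc(OCOC)c1 | intermediate
3 | 2-iodo-3,5-bis(methoxymethoxy)phenol | Oc1cc(OCOC)cc(OCOC)c1I | intermediate
4 | isoprene (2-methylbuta-1,3-diene) | C=CC(C)=C | starting material
5 | (2S)-4,6-bis(methoxymethoxy)-2-(prop-1-en-2-yl)-2,3-dihydro-1-benzofuran | C=C(C)[C@@H]1Cc2c(OCOC)cc(OCOC)cc2O1 | intermediate
6 | (2S)-2-(2-hydroperoxypropan-2-yl)-4,6-bis(methoxymethoxy)-2,3-dihydro-1-benzofuran (not isolated) | CC(C)(OO)[C@@H]1Cc2c(OCOC)cc(OCOC)cc2O1 | intermediate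
7 | 2-[(2S)-4,6-bis(methoxymethoxy)-2,3-dihydro-1-benzofuran-2-yl]propan-2-ol | CC(C)(O)[C@@H]1Cc2c(OCOC)cc(OCOC)cc2O1 | intermediate
8 | triethyl({2-[(2S)-4,6-bis(methoxymethoxy)-2,3-dihydro-1-benzofuran-2-yl]propan-2-yl}oxy)silane | CC[Si](CC)(CC)OC(C)(C)[C@@H]1Cc2c(OCOC)cc(OCOC)cc2O1 | intermediate
9 | p-coumaric acid, (E)-3-(4-hydroxyphenyl)prop-2-enoic acid | O=C(O)/C=C/c1ccc(O)cc1 | starting material
10 | (E)-3-(4-hydroxyphenyl)-N-methoxy-N-methylprop-2-enamide | CON(C)C(=O)/C=C/c1ccc(O)cc1 | intermediate
11 | (E)-N-methoxy-3-[4-(methoxymethoxy)phenyl]-N-methylprop-2-enamide | CON(C)C(=O)/C=C/c1ccc(OCOC)cc1 | intermediate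
12 | C5-lithio derivative of 8 (not isolated) | CC[Si](CC)(CC)OC(C)(C)[C@@H]1Cc2c(OCOC)c([Li])c(OCOC)cc2O1 | intermediate
13 | lithium alkoxide of the N-methoxy-N-methyl hemiaminal, the tetrahedral adduct of 12 on 11; carbinol carbon undefined (not isolated) | CC[Si](CC)(CC)OC(C)(C)[C@@H]1Cc2c(OCOC)c(C(O[Li])(N(C)OC)/C=C/c3ccc(OCOC)cc3)c(OCOC)cc2O1 | intermediate
14 | (E)-1-[(2S)-4,6-bis(methoxymethoxy)-2-{2-[(triethylsilyl)oxy]propan-2-yl}-2,3-dihydro-1-benzofuran-5-yl]-3-[4-(methoxymethoxy)phenyl]prop-2-en-1-one | CC[Si](CC)(CC)OC(C)(C)[C@@H]1Cc2c(OCOC)c(C(=O)/C=C/c3ccc(OCOC)cc3)c(OCOC)cc2O1 | intermediate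
15 | (E)-1-[(2S)-4,6-dihydroxy-2-(2-hydroxypropan-2-yl)-2,3-dihydro-1-benzofuran-5-yl]-3-(4-hydroxyphenyl)prop-2-en-1-one | CC(C)(O)[C@@H]1Cc2c(cc(O)c(C(=O)/C=C/c3ccc(O)cc3)c2O)O1 | target

## Step count and risks

Total step count: 9. Longest linear sequence: 7 (steps 1, 2, 3, 4, 5, 8, 9).

**1. Step 3.**
- **What may go wrong:** enantiodiscrimination at C–O bond formation may be too weak on a doubly ortho-substituted, electron-rich aryl–palladium. Protodeiodination, carbopalladation at the methyl-bearing alkene of isoprene and palladium-catalysed addition of the phenol to the diene can also compete.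
- **Fallback:** it sets out from 3 and comes back at 7, so steps 3 and 4 are bypassed. Stille coupling of 3 with tributyl(3-methylbut-2-en-1-yl)stannane (Pd(PPh3)4, DMF, heat) should give the 2-prenylphenol F1. This is silylated (TBSCl, imidazole) to the aryl TBS ether F2. Shi epoxidation with the fructose-derived ketone antipode matched to the R product should give the (R)-epoxide F3. TBAF then frees the phenoxide, which opens the epoxide at its secondary carbon in a 5-exo-tet closure with inversion. That forms O1–C2 with the S configuration and gives the tertiary alcohol 7 directly.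

**2. Step 8.**
- **What may go wrong:** metalation may occur partly at C7 instead of C5. Addition of the doubly ortho-substituted aryllithium to the cinnamoyl amide may also be sluggish or go in the conjugate sense.
- **Fallback:** it sets out from 8 and comes back at 14. The lithiated species 12 is quenched with the small electrophile N-methoxy-N-methylacetamide to give the methyl ketone F4, a stage at which any regioisomeric ketone can be separated before the cinnamoyl partner is spent. The enone is then built from the other side by Claisen–Schmidt condensation of F4 with commercial 4-(methoxymethoxy)benzaldehyde (KOH, EtOH, rt). This forms the Cα=Cβ bond with E geometry and delivers 14.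

**3. Step 9.**
- **What may go wrong:** the liberated C4 and C6 phenols may close onto the enone by oxa-Michael addition (chalcone–flavanone isomerisation) during acidolysis or work-up. Acid-induced loss of the tertiary hydroxyl is a lesser concern.
- **Fallback:** it sets out from 14 and comes back at 15. The acidolysis is driven to completion without regard to ring closure (HCl, MeOH, reflux). This should give the linear flavanone F5 (closure through the C6 oxygen) and the angular flavanone F6 (closure through the C4 oxygen), each as a pair of epimers at the new benzylic carbon. The mixture is then reopened by retro-oxa-Michael (E1cB) cleavage in concentrated aqueous KOH under argon, where the chalcone polyphenolate is the stable form. Rapid acidification at 0 °C should release 15. C2 of the dihydrofuran carries no acidic hydrogen and is not affected.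

## Further compounds

F1 | step 3 | 3,5-bis(methoxymethoxy)-2-(3-methylbut-2-en-1-yl)phenol | CC(C)=CCc1c(O)cc(OCOC)cc1OCOC
F2 | step 3 | tert-butyl[3,5-bis(methoxymethoxy)-2-(3-methylbut-2-en-1-yl)phenoxy]dimethylsilane | CC(C)=CCc1c(O[Si](C)(C)C(C)(C)C)cc(OCOC)cc1OCOC
F3 | step 3 | tert-butyl(2-{[(2R)-3,3-dimethyloxiran-2-yl]methyl}-3,5-bis(methoxymethoxy)phenoxy)dimethylsilane | CC1(C)O[C@@H]1Cc2c(O[Si](C)(C)C(C)(C)C)cc(OCOC)cc2OCOC
F4 | step 8 | 1-[(2S)-4,6-bis(methoxymethoxy)-2-{2-[(triethylsilyl)oxy]propan-2-yl}-2,3-dihydro-1-benzofuran-5-yl]ethan-1-one | CC[Si](CC)(CC)OC(C)(C)[C@@H]1Cc2c(OCOC)c(C(C)=O)c(OCOC)cc2O1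
F5 | step 9 | linear dihydrofuranoflavanone, pyranone closed through the C6 oxygen, C4–OH free, epimeric at the new benzylic carbon | CC(C)(O)[C@@H]1Cc2c(O1)cc3OC(CC(=O)c3c2O)c4ccc(O)cc4
F6 | step 9 | angular dihydrofuranoflavanone, pyranone closed through the C4 oxygen, C6–OH free, epimeric at the new benzylic carbon | CC(C)(O)[C@@H]1Cc2c(O1)cc(O)c3C(=O)CC(Oc23)c4ccc(O)cc4
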